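**Plan**

1. Retrosynthesis first cuts the two pyran bonds O1'–C2 and C3'–C4' (inverse-demand oxa-Diels–Alder), which gives (−)-β-pinene and isobutylidene syncarpic acid (from syncarpic acid and isovaleraldehyde).
2. The pinane is then traced back to a bornane: its six-membered ring C1–C2–C3–C4–C5–C6 (the one holding the CMe2 carbon) comes from the five-membered ring C1–C6–C5–C4–C7 of an endo-bornan-2-yl sulfonate by a 1,2-shift of the CMe2 carbon from C1 to C2.
3. The feature that allows this: in the endo sulfonate the C1–C7 bond is anti-periplanar to the C2–O bond, and C1 carries C10 (the future C3' of the pyran), so a silyl group on C10 can stabilise the rearranged pinan-2-yl cation and then leave, fixing the exocyclic C2=C10 alkene.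
4. Forward: (−)-borneol → alcohol-directed C10–H silylation through a temporary oxasilolane ring → ring opening and mesylation → ring expansion to (−)-β-pinene (four- and six-membered rings at once) → domino Knoevenagel/oxa-Diels–Alder, which closes the pyran ring and the spiro centre.
5. Stereochemistry: C1 and C5 of the pinane are C2 and C4 of (−)-borneol (chiral pool); the spiro carbon C2 is set by cycloaddition on the alkene face away from the CMe2 bridge, and C4' by the endo/exo preference of the same step.

Key step: step 3

Remark: bornane numbering (C7 = CMe2 bridge, C10 = carbon on C1) is used for the borneol-derived compounds, pinane numbering (C6 = CMe2 bridge, C10 = exocyclic carbon) for β-pinene and the terpene half of the target, and primed chromene numbering for the pyran half; β-triketones are drawn as one enol tautomer.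

Step 1
Reactants: 1 (−)-borneol
Product: 3 oxasilolane of (−)-borneol (five-membered ring C2–O–SiEt2–C10–C1), via hydridosilyl ether 2 (not isolated)
Conditions: Et2SiH2, [Ir(cod)(OMe)]2 (cat.), THF, rt; then [Ir(cod)(OMe)]2 (cat.), 3,4,7,8-tetramethyl-1,10-phenanthroline (cat.), norbornene, THF, 100 °C
Reagents that add atoms: diethylsilane, CC[SiH2]CC
Why: Dehydrogenative O-silylation followed by iridium-catalysed alcohol-directed γ-C(sp3)–H silylation should close the oxasilolane on the only primary γ-C–H bonds of 1 (the C10 methyl on C1), a known reaction type for secondary alcohols that carry a γ-methyl group; no stereocentre is made and the endo C2–O configuration is kept.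

Step 2
Reactants: 3 oxasilolane of (−)-borneol
Product: 5 endo-10-[diethyl(methyl)silyl]bornan-2-yl methanesulfonate, via lithium alkoxide 4 (not isolated)
Conditions: MeLi, THF, −78 to 0 °C; then MsCl, −78 to 0 °C
Reagents that add atoms: methyllithium, [Li]C; methanesulfonyl chloride, CS(=O)(=O)Cl
Why: Nucleophilic substitution at silicon by the organolithium cleaves the strained Si–O bond and frees the endo lithium alkoxide, which is O-mesylated in the same flask; C2 keeps its configuration because no bond to it is broken.

Step 3
Reactants: 5 endo-10-[diethyl(methyl)silyl]bornan-2-yl methanesulfonate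
Product: 6 (−)-β-pinene
Conditions: 2,6-lutidine, CF3CH2OH, 40 °C
Reagents that add atoms: none
Why: Proposed new method: ionisation of the endo mesylate in the ionising, weakly nucleophilic alcohol is assisted by the anti-periplanar C1–C7 bond (bornane numbering), so the CMe2 carbon shifts from C1 to C2 (Wagner–Meerwein 1,2-shift) and the positive charge arrives at C1, β to silicon, where solvent attack on silicon gives the exocyclic C=CH2 bond; the strong Si–O bond formed pays for the strain of the new four-membered ring, so the bornyl-to-pinanyl direction, normally uphill, becomes irreversible under buffered kinetic conditions. The closest known reaction type is the silicon-terminated Wagner–Meerwein rearrangement of norbornyl cations, in which a silyl group β to the rearranged cation is lost to give a single alkene, together with the pinanyl–bornyl cation shift of terpene chemistry that is run here in reverse. No ring is closed by an exo or endo cyclisation: the six-membered ring C1–C2–C3–C4–C5–C6 and the four-membered ring C1–C6–C5–C7 of 6 (pinane numbering) both arise from the one suprafacial 1,2-shift, by which the five-membered ring C1–C6–C5–C4–C7 of the bornane takes up the carbinol carbon and grows by one atom. The only stereocentre touched is the carbinol carbon, which becomes C1 of 6 with inversion because the migrating carbon enters anti to the leaving group, while C5 of 6 is C4 of 1 unchanged, so that the bicyclic frame can only be (1S,5S). The step needs migration of C7 and not C6, which the endo leaving group secures (an exo group would be anti to C1–C6 and lead to a camphene skeleton), and it needs loss of silicon to outrun opening of the four-membered ring and loss of a ring proton, which the β-silyl effect of the C10–Si bond secures; a 1,3-elimination to a cyclopropane is not expected because the C10–Si bond cannot reach the rear side of the C2–O bond.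

Step 4
Reactants: 7 2',4',6'-trihydroxyacetophenone
Product: 8 acetylsyncarpic acid
Conditions: MeI, NaOMe, MeOH, reflux
Reagents that add atoms: iodomethane, CI
Why: Exhaustive C-methylation of the phloroglucinol enolates with dearomatisation (enolate alkylation) is the standard entry to the syncarpic skeleton, the acetyl group blocking the third ring carbon; no stereocentre is formed.

Step 5
Reactants: 8 acetylsyncarpic acid
Product: 9 syncarpic acid
Conditions: 6 M HCl (aq), reflux
Reagents that add atoms: none
Why: Acid-mediated retro-Claisen-type deacylation of the β-triketone removes the acetyl group as acetic acid and leaves the stable enolised trione; no stereocentre is formed.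

Step 6
Reactants: 6 (−)-β-pinene; 9 syncarpic acid; 10 isovaleraldehyde
Product: 12 target spiro-chromenedione, via isobutylidene syncarpic acid 11 (not isolated)
Conditions: ethylenediammonium diacetate (cat.), toluene, 80 °C
Reagents that add atoms: none
Why: Amine-catalysed Knoevenagel condensation gives the electron-poor 1-oxadiene 11, which adds to the electron-rich 1,1-disubstituted alkene of 6 in an inverse-electron-demand oxa-Diels–Alder reaction with oxygen bonding to the more substituted carbon; attack on the alkene face away from the CMe2 bridge should set the spiro carbon C2 (R), and the transition state that places the ring CH2 (C3) and not the bulkier bridgehead C1 under the heterodiene should set C4' (S), the C4' epimer being the expected minor product to be removed by chromatography.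

**Compound list**

1 | (−)-borneol, (1S,2R,4S)-1,7,7-trimethylbicyclo[2.2.1]heptan-2-ol (endo alcohol) | C[C@@]12CC[C@@H](C[C@H]1O)C2(C)C | starting material
2 | diethyl{[(1S,2R,4S)-1,7,7-trimethylbicyclo[2.2.1]heptan-2-yl]oxy}silane (endo silyl ether with one Si–H) | C[C@@]12CC[C@@H](C[C@H]1O[SiH](CC)CC)C2(C)C | intermediate
3 | oxasilolane of (−)-borneol: 2,2-diethyl-1,2-oxasilolane ring fused to the bornane through the endo C2–O bond and C10 (bornane centres 1R,2R,4S) | CC[Si]1(CC)C[C@@]23CC[C@@H](C[C@H]2O1)C3(C)C | intermediate
4 | lithium (1R,2R,4S)-1-{[diethyl(methyl)silyl]methyl}-7,7-dimethylbicyclo[2.2.1]heptan-2-olate (endo) | CC[Si](C)(CC)C[C@@]12CC[C@@H](C[C@H]1[O-])C2(C)C.[Li+] | intermediate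
5 | (1R,2R,4S)-1-{[diethyl(methyl)silyl]methyl}-7,7-dimethylbicyclo[2.2.1]heptan-2-yl methanesulfonate (endo mesylate) | CC[Si](C)(CC)C[C@@]12CC[C@@H](C[C@H]1OS(C)(=O)=O)C2(C)C | intermediate
6 | (−)-β-pinene, (1S,5S)-6,6-dimethyl-2-methylidenebicyclo[3.1.1]heptane | C=C1CC[C@H]2C[C@@H]1C2(C)C | intermediate
7 | 2',4',6'-trihydroxyacetophenone | CC(=O)c1c(O)cc(O)cc1O | starting material
8 | acetylsyncarpic acid, 2-acetyl-3-hydroxy-4,4,6,6-tetramethylcyclohex-2-ene-1,5-dione | CC(=O)C1=C(O)C(C)(C)C(=O)C(C)(C)C1=O | intermediate
9 | syncarpic acid, 3-hydroxy-4,4,6,6-tetramethylcyclohex-2-ene-1,5-dione | OC1=CC(=O)C(C)(C)C(=O)C1(C)C | intermediate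
10 | isovaleraldehyde, 3-methylbutanal | CC(C)CC=O | starting material
11 | isobutylidene syncarpic acid, 2,2,4,4-tetramethyl-6-(3-methylbutylidene)cyclohexane-1,3,5-trione | CC(C)CC=C1C(=O)C(C)(C)C(=O)C(C)(C)C1=O | intermediate
12 | (1R,2R,4'S,5S)-6,6,6',6',8',8'-hexamethyl-4'-(2-methylpropyl)-3',4'-dihydrospiro[bicyclo[3.1.1]heptane-2,2'-chromene]-5',7'(6'H,8'H)-dione | CC(C)C[C@H]1C[C@@]2(CC[C@H]3C[C@@H]2C3(C)C)OC2=C1C(=O)C(C)(C)C(=O)C2(C)C | target

**Step count**

Total: 6 steps. Longest linear sequence: 4 steps (steps 1, 2, 3, 6); steps 4 and 5 prepare syncarpic acid.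

**Steps most likely to fail**

Step 3 (Proposed new method). What may go wrong: after the 1,2-shift the cation opens its four-membered ring to a monocyclic p-menthenyl cation, or loses a ring proton, faster than solvent removes silicon; partial return to the bornyl cation would then also lead to camphene-type alkenes. The fallback uses known chemistry throughout and keeps the same five-to-six ring expansion, but drives it by carbonyl formation instead of silicon loss. It sets out from 3 and comes back at 6. Tamao–Fleming oxidation of 3 (H2O2, KF, KHCO3, THF/MeOH) should give 10-hydroxyborneol F1. Oxidation of the primary alcohol only (TEMPO cat., PhI(OAc)2, CH2Cl2) should give 2-endo-hydroxybornan-10-al F2. MsCl/Et3N then gives 2-endo-(methanesulfonyloxy)bornan-10-al F3. Baeyer–Villiger oxidation with mCPBA, with migration of the tertiary bridgehead carbon of this non-enolisable aldehyde, should give 2-endo-(methanesulfonyloxy)-7,7-dimethylbicyclo[2.2.1]heptan-1-yl formate F4. K2CO3 in MeOH cleaves the formate, and the bridgehead alkoxide drives the anti-periplanar C1–C7 bond onto C2 with loss of mesylate (semipinacol rearrangement) to give (+)-nopinone F5. Wittig methylenation (Ph3P=CH2, THF) of F5 gives 6.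

Step 6. What may go wrong: the heterodiene is intercepted by a second molecule of 9 (Michael addition) or dimerises before it meets the unactivated alkene, the acidic co-catalyst isomerises the strained alkene, or the endo/exo preference that sets C4' is weak. The fallback sets out from 9 (with 10) and comes back at 12. Condensation of 9, 10 and piperidine (EtOH, rt) should give the isolable Mannich base 3-hydroxy-4,4,6,6-tetramethyl-2-[3-methyl-1-(piperidin-1-yl)butyl]cyclohex-2-ene-1,5-dione F11. Heating F11 with 6 in toluene without any acid releases 11 slowly, by loss of piperidine, in the presence of the alkene and so leads to 12. If the C4' epimer still forms in quantity, it is separated and returned to the same conditions at higher temperature, where cycloreversion to 6 and 11 allows it to be recycled.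

Step 1. What may go wrong: the oxasilolane has to span the endo C2–O bond and C10, which stand at a wide torsion angle in the rigid bornane, so cyclometalation may stall or turn to the secondary C6–H bonds. The fallback is the classical functionalisation of C10 by sulfonation. It sets out from 1 and comes back at 5. Jones oxidation (CrO3, H2SO4, acetone) of 1 gives (−)-camphor F6. Sulfonation (H2SO4, Ac2O) gives (1R)-(−)-10-camphorsulfonic acid F7, which can also be bought. I2/PPh3 in refluxing toluene should give (1R,4S)-10-iodocamphor F8. LDA (the lithium enolate protects the ketone), then t-BuLi (iodine–lithium exchange at C10), then Et2MeSiCl and NH4Cl work-up should give 10-[diethyl(methyl)silyl]camphor F9. Li in liquid NH3 (thermodynamic protonation) should give mainly the endo alcohol 10-[diethyl(methyl)silyl]borneol F10. MsCl/Et3N gives 5.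

**Further compounds**

F1 | step 3 | 10-hydroxyborneol, (1S,2R,4S)-1-(hydroxymethyl)-7,7-dimethylbicyclo[2.2.1]heptan-2-ol | OC[C@@]12CC[C@@H](C[C@H]1O)C2(C)C
F2 | step 3 | 2-endo-hydroxybornan-10-al | O=C[C@@]12CC[C@@H](C[C@H]1O)C2(C)C
F3 | step 3 | 2-endo-(methanesulfonyloxy)bornan-10-al | O=C[C@@]12CC[C@@H](C[C@H]1OS(C)(=O)=O)C2(C)C
F4 | step 3 | 2-endo-(methanesulfonyloxy)-7,7-dimethylbicyclo[2.2.1]heptan-1-yl formate | O=CO[C@@]12CC[C@@H](C[C@H]1OS(C)(=O)=O)C2(C)C
F5 | step 3 | (+)-nopinone, (1R,5S)-6,6-dimethylbicyclo[3.1.1]heptan-2-one | O=C1CC[C@H]2C[C@@H]1C2(C)C
F6 | step 1 | (−)-camphor, (1S,4S)-1,7,7-trimethylbicyclo[2.2.1]heptan-2-one | C[C@@]12CC[C@@H](CC1=O)C2(C)C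
F7 | step 1 | (1R)-(−)-10-camphorsulfonic acid | OS(=O)(=O)C[C@@]12CC[C@@H](CC1=O)C2(C)C
F8 | step 1 | (1R,4S)-10-iodocamphor | IC[C@@]12CC[C@@H](CC1=O)C2(C)C
F9 | step 1 | 10-[diethyl(methyl)silyl]camphor | CC[Si](C)(CC)C[C@@]12CC[C@@H](CC1=O)C2(C)C
F10 | step 1 | 10-[diethyl(methyl)silyl]borneol (endo alcohol) | CC[Si](C)(CC)C[C@@]12CC[C@@H](C[C@H]1O)C2(C)C
F11 | step 6 | 3-hydroxy-4,4,6,6-tetramethyl-2-[3-methyl-1-(piperidin-1-yl)butyl]cyclohex-2-ene-1,5-dione (Mannich base) | CC(C)CC(N1CCCCC1)C1=C(O)C(C)(C)C(=O)C(C)(C)C1=O
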